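**Plan**

1. Core numbering: C1 (pyranone-bearing cyclobutane carbon), C2 (CHMe), C3 (methylated ring-fusion carbon), C8 (ring-fusion CH), C4 (OCH), C5 (=CMe), C6 (=CH), C7 (OCMe).
2. Retrosynthetic cuts, in order: the two C–O bonds of the C4–O–O–C7 bridge (singlet oxygen on a C4=C5–C6=C7 diene); the C7–CH3 bond (cross-coupling of a C7 enol triflate); the pyranone ring, back to a C1 aldehyde and a propionate keto ester; the C–H bonds of the C1 and C2 methyls, back to a CH2–S–CH2 bridge; last C2–C3 and C1–C8 of the cyclobutane.
3. Enabling feature: on the cis-fused cyclobutane C1–C2–C3–C8 the methyls of C1 and C2 are cis and share the convex face with the C3 methyl. C1 and C2 can therefore arrive as one ring alkene (a dihydrothiophene ester) added across C3=C8 of a cyclohexenone whose carbonyl marks C7.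
4. Forward ring order: six-membered carbocycle (from pulegone) → cyclobutane by enone–alkene photocycloaddition (thiolane formed, then excised) → pyranone ring at C1 → peroxide bridge last.
5. Stereochemistry: the ring methyl of (R)-pulegone becomes the C5 methyl, which sends the alkene to the opposite face (absolute configuration of C3 and C8). The thiolane ring and the cis-anti-cis preference fix C1 and C2. C5 is then flattened, and O2 adds anti to the cyclobutane to set C4 and C7.

Key step: step 6

Assumption: methyl 2,5-dihydrothiophene-3-carboxylate 8 is a purchased reagent; stereoisomer mixtures at centres that are later destroyed (in 2, 3, 4, 6, 18, 19) are carried on unseparated; every bicyclo[4.2.0]octa-2,4-diene (13 onward) is kept at or below room temperature to avoid thermal 6π ring opening.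

**Route**

Step 1
Reactants: 1 (R)-pulegone
Product: 2 pulegone oxide (epoxide of the exocyclic C=C, both epimers at the spiro carbon)
Conditions: 30% H2O2, LiOH, MeOH, 0 °C → rt
Reagents that add atoms: hydrogen peroxide, OO
Why: Weitz–Scheffer nucleophilic epoxidation of the electron-poor tetrasubstituted enone; the ring-methyl stereocentre is remote and untouched, and both epoxide epimers converge in step 2.

Step 2
Reactants: 2 pulegone oxide
Product: 3 (5R)-5-methyl-2-(phenylsulfanyl)cyclohexan-1-one (cis/trans mixture at C2)
Conditions: NaSPh, THF, reflux; then H2O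
Reagents that add atoms: sodium benzenethiolate, [Na+].[S-]c1ccccc1
Why: Thiolate opening of the α,β-epoxy ketone at the α-carbon followed by retro-aldol loss of acetone from the β-alkoxide should place sulfur regiospecifically on the α-carbon remote from the methyl-bearing side.

Step 3
Reactants: 3 (5R)-5-methyl-2-(phenylsulfanyl)cyclohexan-1-one
Product: 5 (R)-5-methylcyclohex-2-en-1-one, via sulfoxide 4 (not isolated)
Conditions: mCPBA, CH2Cl2, −78 °C; then toluene, 80 °C
Reagents that add atoms: none
Why: Sulfide oxidation and thermal sulfoxide syn-elimination; the sulfoxide has β-hydrogens only on the CH2 away from the carbonyl, so the enone should form regiospecifically with the stereocentre untouched.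

Step 4
Reactants: 5 (R)-5-methylcyclohex-2-en-1-one
Product: 6 (5R)-1,5-dimethylcyclohex-2-en-1-ol (both carbinol epimers)
Conditions: MeLi, Et2O, −78 °C; then H2O
Reagents that add atoms: methyllithium, [Li]C
Why: 1,2-Addition of a hard organolithium to the enone carbonyl; the new carbinol centre is destroyed in step 5, so its configuration is immaterial.

Step 5
Reactants: 6 (5R)-1,5-dimethylcyclohex-2-en-1-ol
Product: 7 (S)-3,5-dimethylcyclohex-2-en-1-one
Conditions: pyridinium chlorochromate [C5H5NH][CrO3Cl], CH2Cl2, rt
Reagents that add atoms: pyridinium chlorochromate, [O-][Cr](=O)(=O)Cl.c1cc[nH+]cc1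
Why: Babler–Dauben oxidative 1,3-transposition (allylic chromate ester [3,3] shift, then oxidation by hexavalent chromium) moves oxygen to the far alkene carbon and leaves the methyl-bearing stereocentre unchanged, the descriptor becoming S only through the priority change.

Step 6
Reactants: 7 (S)-3,5-dimethylcyclohex-2-en-1-one; 8 methyl 2,5-dihydrothiophene-3-carboxylate
Product: 9 cis-anti-cis thiolane keto ester (methyl 7,9-dimethyl-11-oxo-4-thiatricyclo[5.4.0.0(2,6)]undecane-2-carboxylate: ester on C1, CH2–S–CH2 bridge from C1 to C2 on the convex face, C3 methyl, C5 methyl anti to the cyclobutane, C7 ketone)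
Conditions: 8 (5 equiv), hν (366 nm, Pyrex), CH2Cl2, −40 °C, Ar; filtration through basic Al2O3
Reagents that add atoms: none
Why: Excitation of the enone and intersystem crossing give the twisted triplet, whose β-carbon C3 bonds to the unsubstituted alkene carbon C2 to form a triplet 1,4-biradical (α-keto radical at C8, ester-stabilised tertiary radical at C1) that collapses after spin inversion by C8–C1 coupling. The closest known reaction type is the [2+2] photocycloaddition of 3-alkylcyclohexenones with cycloalkene-1-carboxylates, which gives head-to-head cis-anti-cis adducts. The cyclobutane is the only ring closed, and it closes by radical–radical recombination of the 1,4-biradical. C3 is set by bonding anti to the pseudo-equatorial C5 methyl of the half-chair triplet, C8 follows as the strain-dictated cis ring fusion (basic alumina would epimerise any trans-fused adduct at C8), and C1 and C2 are tied cis by the dihydrothiophene ring, which the cis-anti-cis preference places on the convex face with the ester on the concave face. The step needs head-to-head regiochemistry, secured by the ester through the doubly stabilised biradical, and face selectivity, secured by the C5 methyl inherited from pulegone. The dialkyl sulfide is a poor electron donor towards the weakly oxidising enone triplet and 8 is transparent at 366 nm, so only the enone should be excited.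

Step 7
Reactants: 9 cis-anti-cis thiolane keto ester
Product: 10 keto ester (C1 methyl ester; methyls on C1, C2, C3 all on the convex face; C5 methyl; C7 ketone)
Conditions: Raney Ni (W-2, acetone-deactivated), EtOH, 25–50 °C
Reagents that add atoms: none
Why: Raney nickel hydrogenolysis of both C–S bonds (Mozingo-type desulfurisation) turns the CH2–S–CH2 bridge into the cis C1 and C2 methyls without touching a stereocentre, and the deactivated nickel should spare the ketone.

Step 8
Reactants: 10 keto ester
Product: 12 enone ester (C5=C6, C7=O), via silyl enol ether 11 (not isolated)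
Conditions: LiN(iPr)2, Me3SiCl, THF, −78 °C; then Pd(OAc)2, MeCN, rt
Reagents that add atoms: none
Why: Saegusa–Ito oxidation: the amide base removes a proton from C6, the only unhindered α-position (C8–H is a flanked cyclobutane methine and C3 is quaternary, so no other enone can arise), and Pd(OAc)2 converts the silyl enol ether into the C5=C6 enone by β-hydride elimination, which also erases the C5 relay stereocentre.

Step 9
Reactants: 12 enone ester
Product: 13 dienyl triflate ester (C4=C5–C6=C7 with OSO2CF3 on C7)
Conditions: KN(SiMe3)2 (0.95 equiv), THF, −78 → 0 °C; PhNTf2, −78 °C → rt; then H2O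
Reagents that add atoms: N-phenylbis(trifluoromethanesulfonimide), O=S(=O)(N(c1ccccc1)S(=O)(=O)C(F)(F)F)C(F)(F)F
Why: Thermodynamic dienolate formation and O-triflation: with a slight deficit of base the enolates should equilibrate to the linear endocyclic dienolate deprotonated at C4 (C8–H is shielded by the syn methyls on C1 and C3 and its enolate would be exocyclic to the cyclobutane, while the C5-methyl alternative is the less substituted exocyclic diene), and PhNTf2 traps it on oxygen; no stereocentre is involved.

Step 10
Reactants: 13 dienyl triflate ester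
Product: 14 primary alcohol (CH2OH on C1)
Conditions: iBu2AlH, CH2Cl2, −78 °C; then aq. potassium sodium tartrate
Reagents that add atoms: none
Why: Aluminium hydride reduction of the ester to the neopentyl alcohol; alkenyl triflates are inert to iBu2AlH at this temperature and no stereocentre is touched.

Step 11
Reactants: 14 primary alcohol
Product: 15 aldehyde (CHO on C1)
Conditions: Dess–Martin periodinane, CH2Cl2, rt
Reagents that add atoms: none
Why: Dess–Martin oxidation to a non-enolisable aldehyde (C1 is quaternary, so no epimerisation is possible); the electron-poor dienyl triflate tolerates the acetic acid released.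

Step 12
Reactants: 15 aldehyde; 16 methyl 2-methyl-3-oxopentanoate
Product: 18 aldol adduct (methyl 5-hydroxy-2,4-dimethyl-3-oxopentanoate carrying the core on chain C5; diastereomer mixture), via dianion 17 (not isolated)
Conditions: 16 (3 equiv), LiN(iPr)2 (6 equiv), THF, −78 → 0 °C; then 15, −78 °C; then H2O
Reagents that add atoms: none
Why: γ-Selective aldol addition of the β-keto ester dianion, which reacts at its more basic terminal carbanion, to the non-enolisable aldehyde; the three new chain stereocentres are all removed on pyranone formation, so no control is needed.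

Step 13
Reactants: 18 aldol adduct
Product: 19 β,δ-diketo ester (methyl 2,4-dimethyl-3,5-dioxopentanoate with the core on the C5 carbonyl; tautomer and epimer mixture)
Conditions: Dess–Martin periodinane, CH2Cl2, rt
Reagents that add atoms: none
Why: Dess–Martin oxidation of the β-hydroxy ketone to the 1,3-diketone, a standard entry to triketide pyranone precursors; core stereocentres are unaffected.

Step 14
Reactants: 19 β,δ-diketo ester
Product: 20 4-hydroxy-3,5-dimethyl-2H-pyran-2-one bearing the core at C6
Conditions: DBU, toluene, rt
Reagents that add atoms: none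
Why: Base-mediated cyclisation in which the enol oxygen of the ketone next to C1 acylates on the methyl ester (lactonisation with loss of methanol) and tautomerisation gives the 4-hydroxy-2-pyranone; the chain stereocentres become sp2.

Step 15
Reactants: 20 4-hydroxy-2-pyranone
Product: 21 2-methoxy-3,5-dimethyl-4H-pyran-4-one bearing the core at C6 (C7 enol triflate retained)
Conditions: MeOTf, CH2Cl2, 0 °C → rt; then aq. NaHCO3
Reagents that add atoms: methyl trifluoromethanesulfonate, COS(=O)(=O)C(F)(F)F
Why: O-Methylation of the neutral hydroxypyranone by a hard methylating agent at the lactone carbonyl oxygen gives a 2-methoxy-4-hydroxypyrylium ion that loses a proton to the α-methoxy-γ-pyranone, and the electron-poor dienyl triflate is inert to the acid released.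

Step 16
Reactants: 21 methoxypyranone dienyl triflate
Product: 22 diene (C4=C5–C6=C7 with methyls on C5 and C7)
Conditions: MeZnCl, Pd(PPh3)4 (5 mol %), THF, rt
Reagents that add atoms: methylzinc chloride, C[Zn]Cl
Why: Negishi cross-coupling (oxidative addition of zerovalent palladium into the C7–O triflate bond, transmetalation from zinc, reductive elimination) installs the C7 methyl at room temperature without touching the pyranone or any stereocentre.

Step 17
Reactants: 22 diene
Product: 23 target endoperoxide
Conditions: O2, methylene blue (cat.), visible light, CH2Cl2, 0 °C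
Reagents that add atoms: oxygen, O=O
Why: [4+2] Cycloaddition of singlet oxygen to the ring-locked s-cis diene; O2 should approach the face bearing the C3 methyl and H-8, opposite the cyclobutane and its concave-face pyranone, which sets C4 and C7 with the peroxide bridge anti to the four-membered ring.

**Compound list**

1 | (R)-pulegone | C[C@@H]1CCC(=C(C)C)C(=O)C1 | starting material
2 | pulegone oxide (both epoxide epimers) | C[C@@H]1CCC2(OC2(C)C)C(=O)C1 | intermediate
3 | (5R)-5-methyl-2-(phenylsulfanyl)cyclohexan-1-one | C[C@@H]1CCC(Sc2ccccc2)C(=O)C1 | intermediate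
4 | (5R)-5-methyl-2-(phenylsulfinyl)cyclohexan-1-one | C[C@@H]1CCC(S(=O)c2ccccc2)C(=O)C1 | intermediate (not isolated)
5 | (R)-5-methylcyclohex-2-en-1-one | C[C@@H]1CC=CC(=O)C1 | intermediate
6 | (5R)-1,5-dimethylcyclohex-2-en-1-ol | C[C@@H]1CC=CC(C)(O)C1 | intermediate
7 | (S)-3,5-dimethylcyclohex-2-en-1-one | CC1=CC(=O)C[C@@H](C)C1 | intermediate
8 | methyl 2,5-dihydrothiophene-3-carboxylate | COC(=O)C1=CCSC1 | starting material
9 | cis-anti-cis thiolane keto ester | COC(=O)[C@@]2(CSC5)[C@H]5[C@@]3(C)C[C@H](C)CC(=O)[C@@H]23 | intermediate
10 | keto ester (C1 ester, C7 ketone, methyls on C1, C2, C3, C5) | COC(=O)[C@@]2(C)[C@H](C)[C@@]3(C)C[C@H](C)CC(=O)[C@@H]23 | intermediate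
11 | C6=C7 trimethylsilyl enol ether of 10 | COC(=O)[C@@]2(C)[C@H](C)[C@@]3(C)C[C@H](C)C=C(O[Si](C)(C)C)[C@@H]23 | intermediate (not isolated)
12 | enone ester (C5=C6, C7=O) | COC(=O)[C@@]2(C)[C@H](C)[C@@]3(C)CC(C)=CC(=O)[C@@H]23 | intermediate
13 | dienyl triflate ester | COC(=O)[C@@]2(C)[C@H](C)[C@@]3(C)C=C(C)C=C(OS(=O)(=O)C(F)(F)F)[C@@H]23 | intermediate
14 | C1 hydroxymethyl dienyl triflate | OC[C@@]2(C)[C@H](C)[C@@]3(C)C=C(C)C=C(OS(=O)(=O)C(F)(F)F)[C@@H]23 | intermediate
15 | C1 carbaldehyde dienyl triflate | O=C[C@@]2(C)[C@H](C)[C@@]3(C)C=C(C)C=C(OS(=O)(=O)C(F)(F)F)[C@@H]23 | intermediate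
16 | methyl 2-methyl-3-oxopentanoate | CCC(=O)C(C)C(=O)OC | starting material
17 | dilithium dianion of 16 (C2,C4 bis-enolate) | [Li+].[Li+].CC=C([O-])C(C)=C([O-])OC | intermediate (not isolated)
18 | aldol adduct (δ-hydroxy-β-keto ester) | COC(=O)C(C)C(=O)C(C)C(O)[C@@]2(C)[C@H](C)[C@@]3(C)C=C(C)C=C(OS(=O)(=O)C(F)(F)F)[C@@H]23 | intermediate
19 | β,δ-diketo ester | COC(=O)C(C)C(=O)C(C)C(=O)[C@@]2(C)[C@H](C)[C@@]3(C)C=C(C)C=C(OS(=O)(=O)C(F)(F)F)[C@@H]23 | intermediate
20 | 4-hydroxy-3,5-dimethyl-2H-pyran-2-one with the core at C6 | Cc1c(O)c(C)c(=O)oc1[C@@]2(C)[C@H](C)[C@@]3(C)C=C(C)C=C(OS(=O)(=O)C(F)(F)F)[C@@H]23 | intermediate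
21 | 2-methoxy-3,5-dimethyl-4H-pyran-4-one with the core at C6, C7 enol triflate | COc1oc([C@@]2(C)[C@H](C)[C@@]3(C)C=C(C)C=C(OS(=O)(=O)C(F)(F)F)[C@@H]23)c(C)c(=O)c1C | intermediate
22 | diene (pyranone-substituted pentamethylbicyclo[4.2.0]octadiene) | COc1oc([C@@]2(C)[C@H](C)[C@@]3(C)C=C(C)C=C(C)[C@@H]23)c(C)c(=O)c1C | intermediate
23 | CNP0183511.1 (endoperoxide) | COc1oc([C@@]2(C)[C@H](C)[C@@]3(C)[C@@H]4OO[C@@](C)(C=C4C)[C@@H]23)c(C)c(=O)c1C | target

**Step count and risks**

Total step count: 17. Longest linear sequence: 17 steps (1 → 23; 8 and 16 are purchased).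

Steps most likely to fail:

Step 6. The thioether may intercept the enone triplet (charge-transfer quenching or C–S fragmentation), so that conversion stalls or the head-to-head and facial preferences erode. The fallback moves sulfur to a non-donating oxidation level. Starting from 8, oxidation with NaIO4 (MeOH/H2O, 0 °C) would give methyl 2,5-dihydrothiophene-3-carboxylate 1-oxide F1. Irradiation of F1 with 7 as in step 6 should give the S-oxide of the cis-anti-cis adduct F2 (both sulfur epimers). Raney Ni in EtOH, which deoxygenates and desulfurises sulfoxides, would then deliver keto ester 10, where the route is rejoined.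

Step 9. Deprotonation of 12 may occur at the C5 methyl or at C8 instead of C4, giving regioisomeric dienyl triflates that cannot lead to the ring diene. The fallback separates enolisation from triflation. Starting from 12, soft enolisation with Me3SiOTf/Et3N (CH2Cl2, 0 °C → rt, equilibrating) would give the endocyclic C4=C5–C6=C7 trimethylsilyl dienol ether F3. F3 can be purified, with unwanted isomers returned to 12 by mild acid. CsF/PhNTf2 in DME would then transfer the triflyl group to the regiodefined dienolate and return to 13.

Step 12. The concave-face neopentyl aldehyde may react too slowly with the bulky dianion, leaving recovered aldehyde or allowing attack of the dianion on the triflate sulfur. The fallback assembles the pyranone from a ketone and a three-carbon bis-electrophile. Starting from 15, EtMgBr (THF, −78 °C) would give the secondary carbinol F4. Dess–Martin oxidation would give the ethyl ketone F5, and Me3SiOTf/Et3N its trimethylsilyl enol ether F6. Condensation of F6 with methylmalonyl dichloride (Et2O, −78 °C → rt; Effenberger pyranone synthesis) should close the 4-hydroxy-2-pyranone 20 directly, where the route is rejoined.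

**Further compounds**

F1 | step 6 | methyl 2,5-dihydrothiophene-3-carboxylate 1-oxide | COC(=O)C1=CCS(=O)C1
F2 | step 6 | S-oxide of the cis-anti-cis thiolane keto ester (both sulfur epimers) | COC(=O)[C@@]2(CS(=O)C5)[C@H]5[C@@]3(C)C[C@H](C)CC(=O)[C@@H]23
F3 | step 9 | C4=C5–C6=C7 trimethylsilyl dienol ether of 12 | COC(=O)[C@@]2(C)[C@H](C)[C@@]3(C)C=C(C)C=C(O[Si](C)(C)C)[C@@H]23
F4 | step 12 | secondary carbinol from ethyl addition to 15 (both epimers) | CCC(O)[C@@]2(C)[C@H](C)[C@@]3(C)C=C(C)C=C(OS(=O)(=O)C(F)(F)F)[C@@H]23
F5 | step 12 | C1 ethyl ketone | CCC(=O)[C@@]2(C)[C@H](C)[C@@]3(C)C=C(C)C=C(OS(=O)(=O)C(F)(F)F)[C@@H]23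
F6 | step 12 | trimethylsilyl enol ether of the ethyl ketone | CC=C(O[Si](C)(C)C)[C@@]2(C)[C@H](C)[C@@]3(C)C=C(C)C=C(OS(=O)(=O)C(F)(F)F)[C@@H]23
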